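**Route overview**

- Atom labels: ring A (cyclohexane) C1 = CH bearing ring B, C2 = CH2, C3 = CHBr, C4 = C(Cl)CH3, C5 = CH2, C6 = CHOH; ring B (tetrahydropyran) C7 = oxygen-bearing quaternary carbon on C1, C8 = CHOAc, C9 = CH2, C10 = CHBr, C11 = CMe2.
- Cuts, in retrosynthetic order: C6 is epimerised through its ketone; the O–C11 bond of ring B (bromoetherification of a C10=C11 alkene by the C7 hydroxyl); the C1–C2 bond of ring A together with the C7–O bond (key step); Br and Cl off C3/C4 (back to a Z-alkene); then C5–C6, C9=C10 and C8–C9 of the chain.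
- Enabling feature: in ring A the trans-diequatorial C3–Br/C4–Cl pair beside the C2 methylene is a ring-closed 2-bromo-3-chloro-3-methylalkan-1-ol. C1 and the oxygenated quaternary C7 are the two carbons of an E-trisubstituted alkene whose allylic C6 oxygen can carry an ester, so a C2 electrophile flanked by the C3 bromine can alkylate C1 while the C6 ester delivers oxygen to C7.
- Forward: one linear chain is built from prenyl acetate (allylation, cross-metathesis, vinylogous aldol). A 5,6-dihydropyran-2-one is made only to fix the Z geometry and is reduced open; ring A closes in step 15 (with a transient 1,3-dioxan-2-ylium ring); ring B closes last.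
- Stereochemistry: C8 from catalytic asymmetric allylboration; temporary C6 from the catalytic vinylogous aldol; C3/C4 from catalyst-controlled anti bromochlorination of the Z-alkene; C1/C7 from anti addition across the E-alkene steered by C6; C10 from the chair bromoetherification; C6 is finally inverted by oxidation and equatorial hydride delivery.

Key step: step 15

Assumption: the catalyst antipodes written in steps 2 and 8 follow the sense of induction known for simple substrates; the face of attack stated in each Why line defines the antipode to be used, and step 13 calls for the one that gives 19. (TBS = tert-butyldimethylsilyl, TES = triethylsilyl; open-chain compounds are named with their own chain locants, ring compounds with the atom labels above.)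

Step 1
Reactants: 1 prenyl acetate (3-methylbut-2-en-1-yl acetate)
Product: 2 (2E)-4-acetoxy-2-methylbut-2-enal
Conditions: SeO2 (1.1 equiv), 1,4-dioxane, 80 °C
Reagents that add atoms: selenium dioxide, O=[Se]=O
Why: Riley allylic oxidation (ene reaction, then [2,3]-sigmatropic shift) attacks the E-methyl group of the trisubstituted alkene and should stop at the conjugated E-aldehyde, the acetoxymethyl end being deactivated.

Step 2
Reactants: 2 (2E)-4-acetoxy-2-methylbut-2-enal; 3 allylboronic acid pinacol ester
Product: 5 (2E,4S)-4-hydroxy-3-methylhepta-2,6-dien-1-yl acetate, via pinacol borate ester 4 (not isolated)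
Conditions: (S)-TRIP phosphoric acid (5 mol %), toluene, −30 °C; aq. NaHCO3 work-up
Reagents that add atoms: none
Why: chiral phosphoric acid-catalysed allylboration through a closed six-membered chair transition state in which the acid activates the boronate; the (S)-acid should deliver allyl to the Si face of the aldehyde, which sets the future C8 as S.

Step 3
Reactants: 5 (2E,4S)-4-hydroxy-3-methylhepta-2,6-dien-1-yl acetate; 6 2-methylbut-2-ene
Product: 7 (2E,4S)-4-hydroxy-3,7-dimethylocta-2,6-dien-1-yl acetate
Conditions: second-generation Grubbs catalyst (3 mol %), 2-methylbut-2-ene (excess)/CH2Cl2, 35 °C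
Reagents that add atoms: none
Why: olefin cross-metathesis of the terminal alkene with excess 2-methylbut-2-ene should exchange =CH2 for =CMe2, the trisubstituted allylic-acetate alkene being too hindered to enter the catalytic cycle.

Step 4
Reactants: 7 (2E,4S)-4-hydroxy-3,7-dimethylocta-2,6-dien-1-yl acetate
Product: 8 (2E,4S)-4-(TBS-oxy)-3,7-dimethylocta-2,6-dien-1-yl acetate
Conditions: TBSCl, imidazole, DMF, rt
Reagents that add atoms: tert-butyldimethylsilyl chloride, CC(C)(C)[Si](C)(C)Cl
Why: imidazole-promoted silylation of the secondary allylic alcohol gives an ether that should survive hydride, mild acid, bromonium and triflate chemistry up to step 17.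

Step 5
Reactants: 8 (2E,4S)-4-(TBS-oxy)-3,7-dimethylocta-2,6-dien-1-yl acetate
Product: 9 (2E,4S)-4-(TBS-oxy)-3,7-dimethylocta-2,6-dien-1-ol
Conditions: K2CO3 (0.2 equiv), MeOH, 0 °C
Reagents that add atoms: none
Why: base-catalysed transesterification (Zemplén-type deacetylation) frees the primary allylic alcohol and leaves the silyl ether untouched.

Step 6
Reactants: 9 (2E,4S)-4-(TBS-oxy)-3,7-dimethylocta-2,6-dien-1-ol
Product: 10 (2E,4S)-4-(TBS-oxy)-3,7-dimethylocta-2,6-dienal
Conditions: activated MnO2 (excess), CH2Cl2, rt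
Reagents that add atoms: none
Why: MnO2 oxidises only the allylic alcohol and should keep the E geometry of the enal.

Step 7
Reactants: 11 methyl 3-methylbut-2-enoate
Product: 12 1-methoxy-3-methyl-1-(trimethylsilyloxy)buta-1,3-diene
Conditions: LiN(iPr)2 (commercial solution), THF, −78 °C; Me3SiCl, −78 °C to rt; distillation
Reagents that add atoms: chlorotrimethylsilane, C[Si](C)(C)Cl
Why: kinetic γ-deprotonation of the senecioate gives the extended dienolate, which is trapped on oxygen as the silyl ketene acetal.

Step 8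
Reactants: 10 (2E,4S)-4-(TBS-oxy)-3,7-dimethylocta-2,6-dienal; 12 1-methoxy-3-methyl-1-(trimethylsilyloxy)buta-1,3-diene
Product: 14 (6S)-6-[(1E,3S)-3-(TBS-oxy)-2,6-dimethylhepta-1,5-dien-1-yl]-4-methyl-5,6-dihydro-2H-pyran-2-one, via Z-hydroxy ester 13 (not isolated)
Conditions: Cu(OTf)2 (10 mol %), (S)-Tol-BINAP (11 mol %), Bu4N[Ph3SiF2] (20 mol %), THF, −78 °C to rt; then 1 M aq. HCl/THF, 0 °C, brief
Reagents that add atoms: none
Why: catalytic asymmetric vinylogous Mukaiyama aldol (a formal hetero-Diels–Alder reaction) in which the ligated copper dienolate adds through its γ-carbon to the Si face of the aldehyde, setting C6 as S, and the Z-configured adduct lactonises so that the C3=C4 alkene is locked as Z.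

Step 9
Reactants: 14 dihydropyranone (6S; side chain 1E,3S)
Product: 15 (2Z,5S,6E,8S)-8-(TBS-oxy)-3,7,11-trimethyldodeca-2,6,10-triene-1,5-diol
Conditions: iBu2AlH (3.5 equiv), CH2Cl2, −78 to 0 °C; aq. potassium sodium tartrate
Reagents that add atoms: none
Why: hydride reduction of the unsaturated lactone through its lactol (1,2-reduction) opens the ring to the diol and carries the ring-enforced Z geometry into the chain.

Step 10
Reactants: 15 (2Z,5S,6E,8S)-8-(TBS-oxy)-3,7,11-trimethyldodeca-2,6,10-triene-1,5-diol
Product: 16 (2Z,5S,6E,8S)-8-(TBS-oxy)-1-(TES-oxy)-3,7,11-trimethyldodeca-2,6,10-trien-5-ol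
Conditions: Et3SiCl (1.05 equiv), imidazole, CH2Cl2, −40 °C
Reagents that add atoms: chlorotriethylsilane, CC[Si](Cl)(CC)CC
Why: silylation at low temperature should select the primary over the hindered secondary hydroxyl.

Step 11
Reactants: 16 mono-TES ether (C6 hydroxyl free)
Product: 17 (2Z,5S,6E,8S)-8-(TBS-oxy)-1-(TES-oxy)-3,7,11-trimethyldodeca-2,6,10-trien-5-yl chloroacetate
Conditions: (ClCH2CO)2O, pyridine, DMAP (cat.), CH2Cl2, 0 °C
Reagents that add atoms: chloroacetic anhydride, O=C(CCl)OC(=O)CCl
Why: DMAP-catalysed acylation installs on the C6 oxygen the ester that will terminate the cyclisation and that can later be cleaved beside an acetate.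

Step 12
Reactants: 17 TES ether chloroacetate
Product: 18 (2Z,5S,6E,8S)-1-hydroxy-8-(TBS-oxy)-3,7,11-trimethyldodeca-2,6,10-trien-5-yl chloroacetate
Conditions: AcOH/THF/H2O (3:1:1), rt
Reagents that add atoms: none
Why: acid hydrolysis cleaves a primary TES ether much faster than a secondary TBS ether, and the chloroacetate is stable to acid.

Step 13
Reactants: 18 Z-allylic alcohol (C6 chloroacetate)
Product: 19 (2R,3R,5S,6E,8S)-2-bromo-3-chloro-1-hydroxy-8-(TBS-oxy)-3,7,11-trimethyldodeca-6,10-dien-5-yl chloroacetate
Conditions: chiral tridentate Schiff-base ligand (salicylaldimine of a 1,1-diaryl amino alcohol, 20 mol %), ClTi(OiPr)3 (1.1 equiv), N-bromosuccinimide (1.05 equiv), hexanes, −20 °C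
Reagents that add atoms: N-bromosuccinimide, O=C1CCC(=O)N1Br; chlorotitanium triisopropoxide, CC(C)O[Ti](Cl)(OC(C)C)OC(C)C
Why: titanium-alkoxide-directed catalytic enantioselective bromochlorination, in which the bromonium forms only at the alkene of the titanium-bound allylic alcohol and titanium-bound chloride opens it anti at the tertiary C4, should give Br on C3 and Cl on C4 (3R,4R by the atom labels) and leave the two alkenes without a free hydroxyl untouched.

Step 14
Reactants: 19 open-chain bromochloride (primary alcohol)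
Product: 20 primary triflate of 19 (used at once as a cold solution)
Conditions: Tf2O (1.1 equiv), 2,6-di-tert-butyl-4-methylpyridine (1.5 equiv), CH2Cl2, −78 °C
Reagents that add atoms: triflic anhydride, O=S(=O)(OS(=O)(=O)C(F)(F)F)C(F)(F)F
Why: O-sulfonylation of the only free hydroxyl with a non-nucleophilic base gives a β-bromoalkyl triflate that should persist at −78 °C in a non-ionising solvent.

Step 15
Reactants: 20 primary triflate
Product: 23 ring A hydroxy ester (C7 tertiary alcohol; C6 equatorial chloroacetate; C1S C3R C4R C6S C7S C8S), via bromonium triflate 21 (not isolated), via dioxanylium triflate 22 (not isolated)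
Conditions: CH2Cl2/(CF3)2CHOH 4:1 (0.005 M), 2,6-di-tert-butyl-4-methylpyridine, −60 to −20 °C; then sat. aq. NaHCO3/THF, 0 °C to rt
Reagents that add atoms: water, O
Why: Proposed new method: in the ionising, non-nucleophilic medium the C3 bromine should displace the primary triflate to give the C2–C3 bromonium 21, which the C1=C7 alkene opens at the unhindered primary C2 while the chloroacetate carbonyl adds to the developing C7 cation anti to the new C–C bond, giving dioxanylium 22 that bicarbonate hydrolyses to the C7 alcohol and the C6 ester (the less hindered secondary ester, to which any C7 ester should migrate under the same conditions). The closest known reaction types are the stereospecific generation of bromonium ions from β-bromo sulfonates or vicinal bromochlorides in fluorinated alcohols with capture by alkenes, the π-route solvolysis of 5-alkenyl sulfonates, and neighbouring-ester termination of cation–olefin cyclisations. Ring A closes through a chair by endo opening of the bromonium (C2 and C3 both inside the ring, C7 outside), and the 1,3-dioxan-2-ylium closes by attack of the carbonyl oxygen on C7 (six-membered, both alkene carbons inside, trans-fused to ring A). C1 and C7 are set by anti addition across the E-alkene with the face fixed by C6, since allylic 1,3-strain with the C7 methyl holds C6–H in the alkene plane so that C5 and the ester oxygen reach the alkene from opposite faces, while backside opening leaves the untouched C3–Br equatorial and anti to the new C1–C2 bond, with Cl equatorial and the C4 methyl axial. The step needs attack at C2 rather than C3 and ionisation of the triflate rather than of the tertiary chloride: C3 is neopentylic and deactivated by the adjacent C–Cl bond, triflate is by far the better leaving group at low temperature, no external nucleophile or other alkene within six-ring reach is present, and the product cannot ionise further because its Br and Cl are gauche.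

Step 16
Reactants: 23 ring A hydroxy ester
Product: 24 bromotetrahydropyran (C8 TBS ether; C6 chloroacetate; C10S)
Conditions: 2,4,4,6-tetrabromocyclohexa-2,5-dienone (1.2 equiv), MeNO2, 0 °C to rt, dark
Reagents that add atoms: 2,4,4,6-tetrabromocyclohexa-2,5-dienone, O=C1C(Br)=CC(Br)(Br)C=C1Br
Why: bromoetherification in which the bromonium of the C10=C11 alkene is opened anti by the C7 hydroxyl at tertiary C11 (six-membered ring) through a chair with Br equatorial and the C7 methyl, not the cyclohexyl group, axial should set C10 as S.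

Step 17
Reactants: 24 bromotetrahydropyran
Product: 25 C8 alcohol (C6 chloroacetate retained)
Conditions: HF·pyridine, pyridine/THF, 0 °C to rt
Reagents that add atoms: none
Why: buffered fluoride desilylation removes the TBS ether without touching the chloroacetate or the halides.

Step 18
Reactants: 25 C8 alcohol
Product: 26 C8 acetate C6 chloroacetate
Conditions: Ac2O, DMAP, pyridine, rt
Reagents that add atoms: acetic anhydride, CC(=O)OC(C)=O
Why: DMAP-catalysed acyl transfer should acetylate the hindered axial C8 hydroxyl, the only free hydroxyl present.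

Step 19
Reactants: 26 C8 acetate C6 chloroacetate
Product: 27 C8 acetate C6 equatorial alcohol (C6S)
Conditions: K2CO3 (0.1 equiv), MeOH, −10 °C, brief
Reagents that add atoms: none
Why: an α-chloro ester is methanolysed far faster than an acetate, so brief cold base-catalysed transesterification should free only the C6 hydroxyl.

Step 20
Reactants: 27 C6 equatorial alcohol
Product: 28 C6 ketone with C8 acetate
Conditions: Dess–Martin periodinane, NaHCO3, CH2Cl2, 0 °C to rt
Reagents that add atoms: none
Why: Dess–Martin oxidation under buffered, non-basic conditions should give the ketone without epimerising C1 or eliminating the β-oxygen at C7 or the β-chloride at C4.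

Step 21
Reactants: 28 C6 ketone
Product: 29 target (1S,3R,4R,6R,7S,8S,10S by the atom labels)
Conditions: Li[HB(sBu)3] (1.2 equiv), THF, −78 °C; then AcOH, −78 °C
Reagents that add atoms: none
Why: the bulky trialkylborohydride attacks the chair cyclohexanone from the equatorial direction because the axial path is blocked by the axial C4 methyl, which gives the axial C6 alcohol cis to the C1 substituent, and at −78 °C ketone reduction should outrun attack on the acetate and enolisation.

**Compound list**

1 | prenyl acetate (3-methylbut-2-en-1-yl acetate) | CC(C)=CCOC(C)=O | starting material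
2 | (2E)-4-acetoxy-2-methylbut-2-enal | CC(=O)OC/C=C(\C)C=O | intermediate
3 | allylboronic acid pinacol ester | C=CCB1OC(C)(C)C(C)(C)O1 | starting material
4 | pinacol borate ester of 5 | CC(=O)OC/C=C(\C)[C@@H](OB1OC(C)(C)C(C)(C)O1)CC=C | intermediate (not isolated)
5 | (2E,4S)-4-hydroxy-3-methylhepta-2,6-dien-1-yl acetate | CC(=O)OC/C=C(\C)[C@@H](O)CC=C | intermediate
6 | 2-methylbut-2-ene | CC=C(C)C | starting material
7 | (2E,4S)-4-hydroxy-3,7-dimethylocta-2,6-dien-1-yl acetate | CC(=O)OC/C=C(\C)[C@@H](O)CC=C(C)C | intermediate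
8 | (2E,4S)-4-(TBS-oxy)-3,7-dimethylocta-2,6-dien-1-yl acetate | CC(=O)OC/C=C(\C)[C@@H](O[Si](C)(C)C(C)(C)C)CC=C(C)C | intermediate
9 | (2E,4S)-4-(TBS-oxy)-3,7-dimethylocta-2,6-dien-1-ol | OC/C=C(\C)[C@@H](O[Si](C)(C)C(C)(C)C)CC=C(C)C | intermediate
10 | (2E,4S)-4-(TBS-oxy)-3,7-dimethylocta-2,6-dienal | O=C/C=C(\C)[C@@H](O[Si](C)(C)C(C)(C)C)CC=C(C)C | intermediate
11 | methyl 3-methylbut-2-enoate | COC(=O)C=C(C)C | starting material
12 | 1-methoxy-3-methyl-1-(trimethylsilyloxy)buta-1,3-diene | COC(O[Si](C)(C)C)=CC(C)=C | intermediate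
13 | methyl (2Z,5S,6E,8S)-5-hydroxy-8-(TBS-oxy)-3,7,11-trimethyldodeca-2,6,10-trienoate | COC(=O)/C=C(C)\C[C@H](O)/C=C(\C)[C@@H](O[Si](C)(C)C(C)(C)C)CC=C(C)C | intermediate (not isolated)
14 | (6S)-6-[(1E,3S)-3-(TBS-oxy)-2,6-dimethylhepta-1,5-dien-1-yl]-4-methyl-5,6-dihydro-2H-pyran-2-one | CC1=CC(=O)O[C@@H](C1)/C=C(\C)[C@@H](O[Si](C)(C)C(C)(C)C)CC=C(C)C | intermediate
15 | (2Z,5S,6E,8S)-8-(TBS-oxy)-3,7,11-trimethyldodeca-2,6,10-triene-1,5-diol | OC/C=C(C)\C[C@H](O)/C=C(\C)[C@@H](O[Si](C)(C)C(C)(C)C)CC=C(C)C | intermediate
16 | (2Z,5S,6E,8S)-8-(TBS-oxy)-1-(TES-oxy)-3,7,11-trimethyldodeca-2,6,10-trien-5-ol | CC[Si](CC)(CC)OC/C=C(C)\C[C@H](O)/C=C(\C)[C@@H](O[Si](C)(C)C(C)(C)C)CC=C(C)C | intermediate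
17 | (2Z,5S,6E,8S)-8-(TBS-oxy)-1-(TES-oxy)-3,7,11-trimethyldodeca-2,6,10-trien-5-yl chloroacetate | CC[Si](CC)(CC)OC/C=C(C)\C[C@H](OC(=O)CCl)/C=C(\C)[C@@H](O[Si](C)(C)C(C)(C)C)CC=C(C)C | intermediate
18 | (2Z,5S,6E,8S)-1-hydroxy-8-(TBS-oxy)-3,7,11-trimethyldodeca-2,6,10-trien-5-yl chloroacetate | OC/C=C(C)\C[C@H](OC(=O)CCl)/C=C(\C)[C@@H](O[Si](C)(C)C(C)(C)C)CC=C(C)C | intermediate
19 | (2R,3R,5S,6E,8S)-2-bromo-3-chloro-1-hydroxy-8-(TBS-oxy)-3,7,11-trimethyldodeca-6,10-dien-5-yl chloroacetate | OC[C@@H](Br)[C@](C)(Cl)C[C@H](OC(=O)CCl)/C=C(\C)[C@@H](O[Si](C)(C)C(C)(C)C)CC=C(C)C | intermediate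
20 | primary triflate of 19 | O=S(=O)(OC[C@@H](Br)[C@](C)(Cl)C[C@H](OC(=O)CCl)/C=C(\C)[C@@H](O[Si](C)(C)C(C)(C)C)CC=C(C)C)C(F)(F)F | intermediate
21 | C2–C3 bromonium ion of the chain, triflate salt (C3 configuration unchanged) | [Br+]1C[C@@H]1[C@](C)(Cl)C[C@H](OC(=O)CCl)/C=C(\C)[C@@H](O[Si](C)(C)C(C)(C)C)CC=C(C)C.[O-]S(=O)(=O)C(F)(F)F | intermediate (not isolated)
22 | 2-(chloromethyl)-1,3-dioxan-2-ylium triflate trans-fused to ring A through the C6 and C7 oxygens | CC(C)=CC[C@H](O[Si](C)(C)C(C)(C)C)[C@@](C)(O2)[C@H]1C[C@@H](Br)[C@](C)(Cl)C[C@@H]1O[C+]2CCl.[O-]S(=O)(=O)C(F)(F)F | intermediate (not isolated)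
23 | ring A hydroxy ester: C3 Br and C4 Cl trans-diequatorial, C4 methyl axial, C6 equatorial chloroacetate, C1 side chain C7(OH)(CH3)–C8H(OTBS)–CH2–CH=CMe2 (1S,3R,4R,6S,7S,8S) | CC(C)=CC[C@H](O[Si](C)(C)C(C)(C)C)[C@@](C)(O)[C@H]1C[C@@H](Br)[C@](C)(Cl)C[C@@H]1OC(=O)CCl | intermediate
24 | bromotetrahydropyran: ring B closed, C10 Br equatorial (10S), C8 TBS ether, C6 chloroacetate | CC(C)(C)[Si](C)(C)O[C@H]1C[C@H](Br)C(C)(C)O[C@@]1(C)[C@H]1C[C@@H](Br)[C@](C)(Cl)C[C@@H]1OC(=O)CCl | intermediate
25 | C8 alcohol of 24 | O[C@H]1C[C@H](Br)C(C)(C)O[C@@]1(C)[C@H]1C[C@@H](Br)[C@](C)(Cl)C[C@@H]1OC(=O)CCl | intermediate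
26 | C8 acetate, C6 chloroacetate | CC(=O)O[C@H]1C[C@H](Br)C(C)(C)O[C@@]1(C)[C@H]1C[C@@H](Br)[C@](C)(Cl)C[C@@H]1OC(=O)CCl | intermediate
27 | C8 acetate, C6 equatorial alcohol (6S, the C6 epimer of the target) | CC(=O)O[C@H]1C[C@H](Br)C(C)(C)O[C@@]1(C)[C@H]1C[C@@H](Br)[C@](C)(Cl)C[C@@H]1O | intermediate
28 | C6 ketone with C8 acetate | CC(=O)O[C@H]1C[C@H](Br)C(C)(C)O[C@@]1(C)[C@H]1C[C@@H](Br)[C@](C)(Cl)CC1=O | intermediate
29 | target, CNP0166766.1 (1S,3R,4R,6R,7S,8S,10S; C6 hydroxyl axial) | CC(=O)O[C@H]1C[C@H](Br)C(C)(C)O[C@@]1(C)[C@H]1C[C@@H](Br)[C@](C)(Cl)C[C@H]1O | target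

**Step count**

Total: 21 steps. Longest linear sequence: 20 steps (1 to 29 through steps 1–6 and 8–21); step 7 is a one-step side branch.

**Steps most likely to fail**

1. Step 15 (new method). The bromonium may be opened at C3 to a five-membered ring, or the tertiary chloride may ionise before the electron-poor C1=C7 alkene engages C2. The fallback uses only known reaction types, sets out from 18 and rejoins at 24, so that the ring is closed before any halogen is present.
 - Diethyl chlorophosphate and pyridine convert 18 into the allylic diethyl phosphate F1.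
 - Solvolysis of F1 in CH2Cl2/(CF3)2CHOH with 2,6-lutidine, then bicarbonate, follows the classical neryl-to-terpinyl cation–olefin cyclisation with the same ester termination. It should give the halogen-free cyclohexene hydroxy ester F2 (C3=C4 alkene; C1, C6 and C7 as in 23).
 - Bromoetherification as in step 16 closes ring B to the bromotetrahydropyran cyclohexene F3; cold K2CO3/MeOH frees the homoallylic C6 alcohol F4.
 - VO(acac)2/tBuOOH epoxidation directed by that hydroxyl places the epoxide on the C6–O face, giving the epoxy alcohol F5; chloroacetic anhydride restores the ester in the epoxy chloroacetate F6.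
 - MgBr2·OEt2 opens the epoxide trans-diaxially at tertiary C4 to the bromohydrin F7 (C4–Br axial, C3–OH axial).
 - SOCl2/pyridine activates the C3 hydroxyl, the antiperiplanar bromine shifts from C4 to C3, and chloride enters at the tertiary C4, which gives 24.
 - The detour through the epoxide is needed because direct bromochlorination of the ring alkene would open trans-diaxially and place Br trans to the C1 substituent.

2. Step 13. Catalyst control of the alkene face may be eroded by the resident C6 centre, or the bromonium may be captured by the C6 ester instead of chloride. The fallback sets out from 18 and returns at 19.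
 - Sharpless asymmetric epoxidation (Ti(OiPr)4, L-(+)-diethyl tartrate, tBuOOH), which touches only the allylic alcohol alkene, gives the 2,3-epoxy alcohol F8.
 - MgBr2·OEt2 opens F8 at the tertiary C4 with inversion to the bromo diol F9 (C4–Br, C3–OH, C2–OH).
 - Et3SiCl/imidazole protects the primary hydroxyl as the TES ether F10.
 - SOCl2/pyridine converts the C3 hydroxyl into a leaving group that the anti bromine displaces with 1,2-shift while chloride enters at C4, giving the TES-protected bromochloride F11 with the same Br/Cl array as 19.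
 - AcOH/THF/H2O removes the TES group to give 19.

3. Step 16. Closure may take the 5-exo course to a tetrahydrofuran or pass through the other chair, and simple bromination may compete. The fallback sets out from 23 and returns at 24.
 - Reversible oxymercuration with Hg(OCOCF3)2 in MeNO2, which adds oxygen at the tertiary C11 under thermodynamic chair control, followed by aqueous KBr gives the C10 organomercury bromide F12 (mercury equatorial).
 - Bromodemercuration with Br2/LiBr in pyridine, which proceeds with retention, gives 24.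

Further compounds
F1 | step 15 | allylic diethyl phosphate of 18 | CCOP(=O)(OCC)OC/C=C(C)\C[C@H](OC(=O)CCl)/C=C(\C)[C@@H](O[Si](C)(C)C(C)(C)C)CC=C(C)C
F2 | step 15 | halogen-free cyclohexene hydroxy ester (C3=C4 alkene analogue of 23) | CC(C)=CC[C@H](O[Si](C)(C)C(C)(C)C)[C@@](C)(O)[C@H]1CC=C(C)C[C@@H]1OC(=O)CCl
F3 | step 15 | bromotetrahydropyran cyclohexene (C3=C4 alkene analogue of 24) | CC(C)(C)[Si](C)(C)O[C@H]1C[C@H](Br)C(C)(C)O[C@@]1(C)[C@H]1CC=C(C)C[C@@H]1OC(=O)CCl
F4 | step 15 | homoallylic C6 alcohol from F3 | CC(C)(C)[Si](C)(C)O[C@H]1C[C@H](Br)C(C)(C)O[C@@]1(C)[C@H]1CC=C(C)C[C@@H]1O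
F5 | step 15 | C3–C4 epoxy alcohol, epoxide cis to the C6 hydroxyl | CC(C)(C)[Si](C)(C)O[C@H]1C[C@H](Br)C(C)(C)O[C@@]1(C)[C@H]1C[C@@H]2O[C@]2(C)C[C@@H]1O
F6 | step 15 | epoxy chloroacetate from F5 | CC(C)(C)[Si](C)(C)O[C@H]1C[C@H](Br)C(C)(C)O[C@@]1(C)[C@H]1C[C@@H]2O[C@]2(C)C[C@@H]1OC(=O)CCl
F7 | step 15 | trans-diaxial bromohydrin (C4 bromide, C3 alcohol) chloroacetate | CC(C)(C)[Si](C)(C)O[C@H]1C[C@H](Br)C(C)(C)O[C@@]1(C)[C@H]1C[C@H](O)[C@@](C)(Br)C[C@@H]1OC(=O)CCl
F8 | step 13 | 2,3-epoxy alcohol of 18 (C3–C4 cis-epoxide) | OC[C@@H]1O[C@]1(C)C[C@H](OC(=O)CCl)/C=C(\C)[C@@H](O[Si](C)(C)C(C)(C)C)CC=C(C)C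
F9 | step 13 | bromo diol (C4 tertiary bromide, C3 and C2 hydroxyls) | OC[C@H](O)[C@@](C)(Br)C[C@H](OC(=O)CCl)/C=C(\C)[C@@H](O[Si](C)(C)C(C)(C)C)CC=C(C)C
F10 | step 13 | primary TES ether of F9 | CC[Si](CC)(CC)OC[C@H](O)[C@@](C)(Br)C[C@H](OC(=O)CCl)/C=C(\C)[C@@H](O[Si](C)(C)C(C)(C)C)CC=C(C)C
F11 | step 13 | primary TES ether of 19 | CC[Si](CC)(CC)OC[C@@H](Br)[C@](C)(Cl)C[C@H](OC(=O)CCl)/C=C(\C)[C@@H](O[Si](C)(C)C(C)(C)C)CC=C(C)C
F12 | step 16 | C10 bromomercurio tetrahydropyran (mercury in place of the C10 bromine of 24) | CC(C)(C)[Si](C)(C)O[C@H]1C[C@H]([Hg]Br)C(C)(C)O[C@@]1(C)[C@H]1C[C@@H](Br)[C@](C)(Cl)C[C@@H]1OC(=O)CCl
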